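Four neighbouring flasks take the same charge and differ in their temperature history, and the reckoning below starts with Sunday's, at −10 °C.

common to all: substrate 0.10 M; coupling partner 0.300 M; time 1.5 min
- Sunday's: temperature −10 °C
- Saturday's: temperature 5 °C
- Tuesday's: temperature 20 °C
- Wednesday's: at −10 °C until 20 s, from then on at 20 °C

1. the flask with the highest amount of product, in percent of the substrate charged ("all alike" if they lie within 1.5 percentage points) (Sunday's / Saturday's / Tuesday's / Wednesday's / all alike)
2. final product, as a percentage of the substrate charged, in Sunday's
3. final product, as a percentage of the substrate charged, in Saturday's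
4. final product, as a percentage of the substrate charged, in Tuesday's
5. final product, as a percentage of the substrate charged, in Wednesday's

- the constants hold at 20 °C; other temperatures follow from the activation energies and enthalpies

    substrate ⇌ intermediate A (K1 = 6.8, k1 = 0.21 s⁻¹, Ea1 = 78.0 kJ mol⁻¹, ΔH1 = −13.0 kJ mol⁻¹)
    intermediate C → decomposed reagent (k2 = 0.0036 s⁻¹, Ea2 = 83.0 kJ mol⁻¹)
    intermediate B → product (k3 = 0.032 s⁻¹, Ea3 = 80.0 kJ mol⁻¹)
    substrate → intermediate B (k4 = 0.19 s⁻¹, Ea4 = 81.0 kJ mol⁻¹)
    coupling partner + intermediate B ⇌ intermediate C (K5 = 5.5 L mol⁻¹, k5 = 0.068 L mol⁻¹ s⁻¹, Ea5 = 53.0 kJ mol⁻¹, ΔH5 = −40.0 kJ mol⁻¹)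
    (constants at 20 °C)

Substrate goes either reversibly to intermediate A or onward to intermediate B. B goes to product, or is captured reversibly by coupling partner as intermediate C, which decays to decomposed reagent.

The reckoning begins with temperature. From 20 °C down to −10 °C the product step slows by a factor of 42, so for Sunday's flask:

clock = 0.032 s⁻¹ / 42 × 1.5 min = 0.0683

This number is the product clock: the rate constant of the product step multiplied by the time it has run. In a flask held at one temperature, product, as a share of the charge, equals the clock times the time-mean share of B in the flask. Sunday's clock is small, so product there is a small correction to a flask that mainly moves substrate into A and B.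

The steps out of substrate have activation energies of 78.0 kJ mol⁻¹ and 81.0 kJ mol⁻¹, close to the 80.0 kJ mol⁻¹ of the product step, so this reckoning slows them by the same factor. Leaving out the return from A and the capture of B gives:

x = (0.21 s⁻¹ + 0.19 s⁻¹) / 42 × 1.5 min = 0.854

share of substrate's flow going to B = 47.5 %

mean share of B = 47.5 % × (1 − (1 − e^−x)/x) = 15.6 %

product in Sunday's = 0.0683 × 15.6 % = 1.06 %

Capture would lower this figure a little. In Tuesday's flask the clock is 2.88, and in Wednesday's it is 2.26. Both are above one, so the hand reckoning gives their order, Tuesday's ahead, and no percentage.

Three other settings can be turned. Time enters both the clock and the mean share, so Sunday's product should rise faster than time itself. The substrate charge enters neither, because the steps to product are first order, so the percentage should stay put. Coupling partner enters through the capture correction, where it acts as a pseudo-first-order loss of B, with 0.300 M against 0.10 M of substrate.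

The forecast names Tuesday's and gives 0.9 % (0.7 % to 1.2 %) for Sunday's, 13.5 % (11.5 % to 15.5 %) for Saturday's, 55 % (50 % to 59 %) for Tuesday's and 48 % (43 % to 52 %) for Wednesday's. Its Sunday figure lies below the 1.06 % reckoned here. Its grounds include that “product formation is limited by time in the cold flasks”.

The simulation gives 0.933 % for Sunday's, 13.4 % for Saturday's, 54.9 % for Tuesday's and 47.7 % for Wednesday's, so Tuesday's leads, and each value lies inside the forecast's range. For Sunday's, the settings rank time (0.5 points), then coupling partner (under 0.05 points), then substrate (under 0.05 points), and a neighbour charged with 0.060 M of substrate gives 0.933 %.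

Product divided by the clock reads the time-mean share of intermediate B: 13.7 % in Sunday's flask and 19.1 % in Tuesday's. From Sunday's to Tuesday's the clock therefore grows far more than the mean share, by a factor of 42 against 1.39. The time allowed is a part of Sunday's small figure: at 15.0 min Sunday's clock stands at 0.683 and its product at 13.2 %, up by 12 percentage points from 0.933 %, which is 12 % of what is missing.

The constants are assumed; what happens was integrated by code.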